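**Retrosynthetic overview**

1. The benzopyranone (rings A and B) is bought intact as isofraxidin. The only ring made is the oxolane (ring C: O1, C2 bearing CH2OAr, C3 bearing OH and CH3, C4 = CH2, C5 bearing the 2-methylprop-1-enyl group), and it is made last.
2. Key disconnection: ring C is opened at C3–C4 and at O1–C5. This gives an (S)-α-triethylsilyloxy methyl ketone and 4-methylpenta-1,3-diene. In the forward sense one Lewis-acid-promoted formal [3+2] annulation forms both bonds and the C3 and C5 stereocenters, and every carbon and oxygen of the two partners is kept.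
3. Enabling feature: O1 and the tertiary carbinol C3 sit on adjacent ring atoms (C2–C3), so C2–C3 is a masked α-oxy ketone. C5 is allylic to the isobutenyl group, so C4–C5 is the vinyl end of a diene whose attack on the ketone leaves a 1,1-dimethylallyl cation at C5 within reach of O1.
4. The ketone comes from the aryl ether C–O bond (isofraxidin plus (R)-2-vinyloxirane, which supplies C2), silylation, and Wacker-type oxidation of the vinyl group.

Key step: step 4

Remark: (R)-2-vinyloxirane is taken as a purchasable enantiopure building block; it supplies C2 of the oxolane, the only stereocenter not created in the route.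

**Step 1**
Reactants: 1 isofraxidin (7-hydroxy-6,8-dimethoxy-2H-chromen-2-one); 2 (R)-2-vinyloxirane
Product: 3 7-{[(2R)-2-hydroxybut-3-en-1-yl]oxy}-6,8-dimethoxy-2H-chromen-2-one
Conditions: 2 (1.5 equiv), Cs2CO3 (0.3 equiv), DMF, 70 °C, sealed tube
Reagents that add atoms: none
Why: Base-catalysed SN2 opening of a monosubstituted epoxide by the phenoxide at its unsubstituted CH2 terminus (aryl ether formation, an addition with no by-product) does not touch the stereocenter, so the (R) configuration of 2 is carried into 3.

**Step 2**
Reactants: 3 7-{[(2R)-2-hydroxybut-3-en-1-yl]oxy}-6,8-dimethoxy-2H-chromen-2-one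
Product: 4 6,8-dimethoxy-7-{[(2R)-2-(triethylsilyloxy)but-3-en-1-yl]oxy}-2H-chromen-2-one
Conditions: TESCl (1.3 equiv), imidazole (2 equiv), DMF, 0 °C → rt
Reagents that add atoms: chlorotriethylsilane, CC[Si](Cl)(CC)CC
Why: Imidazole-promoted silylation of a secondary alcohol installs a non-chelating triethylsilyl ether, which is needed for the facial selectivity of step 4 and is the group that leaves oxygen in the ring closure of step 4.

**Step 3**
Reactants: 4 6,8-dimethoxy-7-{[(2R)-2-(triethylsilyloxy)but-3-en-1-yl]oxy}-2H-chromen-2-one
Product: 5 6,8-dimethoxy-7-{[(2S)-3-oxo-2-(triethylsilyloxy)butyl]oxy}-2H-chromen-2-one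
Conditions: PdCl2(Quinox) (5 mol %; Quinox = 2-(4,5-dihydro-1,3-oxazol-2-yl)quinoline), AgSbF6 (12 mol %), 70% aq. tBuOOH (12 equiv), CH2Cl2, 0 °C → rt
Reagents that add atoms: tert-butyl hydroperoxide, CC(C)(C)OO
Why: Wacker-type oxidation by the cationic divalent palladium–Quinox catalyst delivers the peroxide oxygen to the internal carbon of a protected allylic alcohol, giving the methyl ketone and not the aldehyde, under near-neutral conditions that should leave the adjacent stereocenter and the electron-poor coumarin alkene untouched (the descriptor changes from R to S only because the priorities change).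

**Step 4**
Reactants: 5 6,8-dimethoxy-7-{[(2S)-3-oxo-2-(triethylsilyloxy)butyl]oxy}-2H-chromen-2-one; 6 4-methylpenta-1,3-diene
Product: 10 7-{[(2S,3R,5R)-3-hydroxy-3-methyl-5-(2-methylprop-1-en-1-yl)oxolan-2-yl]methoxy}-6,8-dimethoxy-2H-chromen-2-one, via allyl cation alkoxytrifluoroborate zwitterion 7 (not isolated), via silyloxonium zwitterion 8 (not isolated), via difluoroboryl ether 9 (not isolated)
Conditions: 6 (4 equiv), BF3·OEt2 (2.5 equiv), 2,6-di-tert-butyl-4-methylpyridine (0.2 equiv), CH2Cl2, −78 → −30 °C; then satd aq. NaHCO3
Reagents that add atoms: none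
Why: Proposed new method: BF3 binds the ketone carbonyl of 5 (monodentate, so no chelate with the silyl ether), the unsubstituted terminus of diene 6 attacks it to give the alkoxytrifluoroborate/1,1-dimethylallyl cation zwitterion 7, the silyl ether oxygen closes onto the secondary allyl terminus to give silyloxonium 8, and fluoride transfer from boron removes the silyl group as Et3SiF to leave 9, which the aqueous work-up hydrolyses to 10. The closest known reaction type is the BF3·OEt2-promoted formal [3+2] annulation of α-triethylsilyloxy aldehydes with allylsilanes and styrenes to oxolan-3-ols; the extension here is to a methyl ketone and to a conjugated diene, whose allyl cation should be at least as stabilised as the β-silyl or benzylic cations of that precedent. Ring C closes in a 5-exo-trig mode at C5 of the E-allyl cation; closure at the tertiary terminus would need a seven-membered ring holding an E-alkene, and a hetero-Diels–Alder path is disfavoured because the Z-methyl group of 6 destabilises the s-cis diene. C3 (R) is set by polar Felkin–Anh (Cornforth) addition, the diene approaching anti to the C2–OSiEt3 bond past the small C2–H, which places the new hydroxyl trans to the aryloxymethyl group. C5 (R) is set in the ring closure, where the alkenyl group should sit pseudo-equatorial and cis to the large, anionic C3–OBF3 group in an envelope transition state, the 3,5-cis relationship that the aldehyde precedent also delivers; C2 is carried over unchanged from 5. The step needs activation of the ketone and not the coumarin lactone (secured by the much lower electrophilicity of the lactone carbonyl and by excess BF3·OEt2) and suppression of proton-initiated diene oligomerisation (secured by the hindered pyridine base and the low temperature).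

**Compound list**

1 | isofraxidin (7-hydroxy-6,8-dimethoxy-2H-chromen-2-one) | COc1cc2ccc(=O)oc2c(OC)c1O | starting material
2 | (R)-2-vinyloxirane | C=C[C@@H]1CO1 | starting material
3 | 7-{[(2R)-2-hydroxybut-3-en-1-yl]oxy}-6,8-dimethoxy-2H-chromen-2-one | COc1cc2ccc(=O)oc2c(OC)c1OC[C@H](O)C=C | intermediate
4 | 6,8-dimethoxy-7-{[(2R)-2-(triethylsilyloxy)but-3-en-1-yl]oxy}-2H-chromen-2-one | COc1cc2ccc(=O)oc2c(OC)c1OC[C@H](O[Si](CC)(CC)CC)C=C | intermediate
5 | 6,8-dimethoxy-7-{[(2S)-3-oxo-2-(triethylsilyloxy)butyl]oxy}-2H-chromen-2-one | COc1cc2ccc(=O)oc2c(OC)c1OC[C@H](O[Si](CC)(CC)CC)C(C)=O | intermediate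
6 | 4-methylpenta-1,3-diene | C=CC=C(C)C | starting material
7 | open-chain zwitterion after C3–C4 bond formation: (2S,3R,5E)-1-aryloxy-3,7-dimethyl-2-(triethylsilyloxy)-3-(trifluoroboranuidyloxy)oct-5-en-7-ylium, aryl = 6,8-dimethoxy-2-oxo-2H-chromen-7-yl | COc1cc2ccc(=O)oc2c(OC)c1OC[C@H](O[Si](CC)(CC)CC)[C@](C)(O[B-](F)(F)F)C/C=C/[C+](C)C | intermediate
8 | (2S,3R,5R)-1-triethylsilyl-oxolan-1-ium zwitterion of the target skeleton with the 3-oxygen as its trifluoroborate | COc1cc2ccc(=O)oc2c(OC)c1OC[C@@H]1[O+]([Si](CC)(CC)CC)[C@@H](C=C(C)C)C[C@@]1(C)O[B-](F)(F)F | intermediate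
9 | (2S,3R,5R)-3-O-difluoroboryl ether of the target | COc1cc2ccc(=O)oc2c(OC)c1OC[C@@H]1O[C@@H](C=C(C)C)C[C@@]1(C)OB(F)F | intermediate
10 | 7-{[(2S,3R,5R)-3-hydroxy-3-methyl-5-(2-methylprop-1-en-1-yl)oxolan-2-yl]methoxy}-6,8-dimethoxy-2H-chromen-2-one | COc1cc2ccc(=O)oc2c(OC)c1OC[C@@H]1O[C@@H](C=C(C)C)C[C@@]1(C)O | target

**Step count and risk**

Total step count: 4. Longest linear sequence: 4 steps (1 → 3 → 4 → 5 → 10).

Steps most likely to fail:

1. Step 4 (Proposed new method).
   - What may go wrong: the BF3-bound methyl ketone may react too slowly with the diene, so that proton-initiated oligomerisation of the diene or early loss of the silyl group takes over. The allyl cation may lose a proton before ring closure. Facial selectivity at C3 or C5 may be eroded, including by re-ionisation of the allylic C5–O bond of the product.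
   - Fallback (known chemistry, stepwise; sets out from 5 and comes back at 10): Hosomi–Sakurai allylation of 5 with allyltrimethylsilane and BF3·OEt2 (CH2Cl2, −78 °C, same Felkin–Anh control) should give the tertiary homoallylic alcohol F1. Cross-metathesis of F1 with 2-methylbut-3-en-2-ol, using the second-generation Hoveyda–Grubbs catalyst (H2IMes)Cl2Ru(=CH-2-(iPrO)C6H4) in CH2Cl2 at 40 °C, should give the E allylic diol F2. HF·pyridine (THF/pyridine, 0 °C) should remove the silyl ether to give the triol F3. Ph3PAuCl/AgOTf-catalysed dehydrative SN2' cyclisation of F3 (CH2Cl2, 4 Å molecular sieves, rt), with the C2 hydroxyl attacking C5 and the tertiary allylic hydroxyl leaving, should close ring C and give 10; the C5 epimers would be separated by chromatography if both form.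

2. Step 3.
   - What may go wrong: loss of the triethylsilyl ether under the Lewis acidic cationic palladium and aqueous peroxide, or partial oxygen delivery to the terminal carbon (aldehyde formation).
   - Fallback (sets out from 4 and comes back at 5): Lemieux–Johnson cleavage of the vinyl group of 4 (OsO4 cat., NaIO4, 2,6-lutidine, dioxane/H2O) should give the α-silyloxy aldehyde F4. MeTi(OiPr)3 (THF, −40 → 0 °C), which adds to aldehydes but not to the lactone, should give the secondary alcohol F5 as a mixture of carbinol epimers. Dess–Martin periodinane (NaHCO3, CH2Cl2) should then converge both epimers on 5.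

3. Step 1.
   - What may go wrong: the hindered phenoxide may attack the allylic epoxide carbon or add in the SN2' sense, or the opening may be so slow that the volatile epoxide is lost.
   - Fallback (sets out from 1 and comes back at 4, replacing steps 1 and 2): purchased (R)-but-3-ene-1,2-diol F6 would be bis-silylated (TESCl, imidazole, DMF) to the bis(triethylsilyl) ether F7. The primary silyl ether would be cleaved selectively (PPTS, MeOH/CH2Cl2, −10 °C) to the primary alcohol (R)-2-(triethylsilyloxy)but-3-en-1-ol F8. Mitsunobu etherification of 1 with F8 (PPh3, DIAD, THF, 0 °C → rt) fixes the ether at the primary carbon without touching the stereocenter and should give 4.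

**Further compounds**

F1 | step 4 | 7-{[(2S,3R)-3-hydroxy-3-methyl-2-(triethylsilyloxy)hex-5-en-1-yl]oxy}-6,8-dimethoxy-2H-chromen-2-one | COc1cc2ccc(=O)oc2c(OC)c1OC[C@H](O[Si](CC)(CC)CC)[C@](C)(O)CC=C
F2 | step 4 | 7-{[(2S,3R,5E)-3,7-dihydroxy-3,7-dimethyl-2-(triethylsilyloxy)oct-5-en-1-yl]oxy}-6,8-dimethoxy-2H-chromen-2-one | COc1cc2ccc(=O)oc2c(OC)c1OC[C@H](O[Si](CC)(CC)CC)[C@](C)(O)C/C=C/C(C)(C)O
F3 | step 4 | 7-{[(2S,3R,5E)-2,3,7-trihydroxy-3,7-dimethyloct-5-en-1-yl]oxy}-6,8-dimethoxy-2H-chromen-2-one | COc1cc2ccc(=O)oc2c(OC)c1OC[C@H](O)[C@](C)(O)C/C=C/C(C)(C)O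
F4 | step 3 | (2S)-3-[(6,8-dimethoxy-2-oxo-2H-chromen-7-yl)oxy]-2-(triethylsilyloxy)propanal | COc1cc2ccc(=O)oc2c(OC)c1OC[C@H](O[Si](CC)(CC)CC)C=O
F5 | step 3 | 7-{[(2S)-3-hydroxy-2-(triethylsilyloxy)butyl]oxy}-6,8-dimethoxy-2H-chromen-2-one (mixture of carbinol epimers) | COc1cc2ccc(=O)oc2c(OC)c1OC[C@H](O[Si](CC)(CC)CC)C(C)O
F6 | step 1 | (R)-but-3-ene-1,2-diol (purchased) | OC[C@H](O)C=C
F7 | step 1 | (3R)-3,4-bis(triethylsilyloxy)but-1-ene | CC[Si](CC)(CC)OC[C@H](O[Si](CC)(CC)CC)C=C
F8 | step 1 | (R)-2-(triethylsilyloxy)but-3-en-1-ol | OC[C@H](O[Si](CC)(CC)CC)C=C
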